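**Plan**
1. Retrosynthetic cuts: first the acyl groups and the γ-lactone (C19–O7, back to an isopropenyl group on C8). Next ring A at C11=C12 (metathesis) and C13–C14 (allylation). Then the fusion bond C1–C10 by a retro-Ireland–Claisen, which opens the ten-membered carbocycle to a 14-membered lactone C14(=O)–O–CH2–C11(Me)=C10. Last the ester C–O, C4–C5 (Ni/Cr), C5=C6 and C10=C11 (Wittig), C8–C17 (Grignard) and C1–C2 (aldol).
2. Enabling feature: on the bond shared by ring A (C1, C10–C14) and the ten-membered ring (C1–C10), quaternary C1 carries the oxygenated C14 and C10 carries the alkenyl carbon C11. C14–C1–C10–C11=C is therefore a γ,δ-unsaturated carbonyl (Claisen retron), and the periphery C1–C14 is a 14-membered ring.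
3. Forward order: open C1–C11 chain, then the 14-membered lactone, then transannular [3,3] contraction to the ten-membered ring. Ring A follows by allylation and metathesis, then the γ-lactone, then the acylations.
4. Stereochemistry: C7 and C9 are bought with D-glucose, and C8 is relayed from them by a convex-face Grignard addition. C2 comes from an Evans aldol, and C4 from a ligand-controlled Ni/Cr coupling (1,3-anti to C2). C1 and C10 are set together in the key step, from the two alkene geometries and from C2 and C9. C14 is set by catalyst control, and C17 by hydroboration (it also remains epimerisable).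

Key step: step 17

Remark: briarane numbering is used throughout, and CH2* is the O-bound allylic carbon on C11, which leaves as ethene in step 20. The anomeric centre of 6 is taken as a mixture, and the acetal carbon of 17–31 as the thermodynamic isomer (aryl equatorial, C3 axial); both centres are removed later. C1 in 12–20 is defined but irrelevant, because step 17 erases it.

Step 1
Reactants: 1 diacetone-D-glucose (1,2:5,6-di-O-isopropylidene-α-D-glucofuranose)
Product: 2 1,2:5,6-di-O-isopropylidene-α-D-ribo-hexofuranos-3-ulose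
Conditions: DMP, CH2Cl2, rt
Reagents that add atoms: none
Why: Dess–Martin oxidation of the only free hydroxyl (sugar C3, the future C8) touches no stereocentre.

Step 2
Reactants: 2 3-ulose
Product: 3 3-C-isopropenyl-1,2:5,6-di-O-isopropylidene-α-D-allofuranose (tertiary OH on the α face)
Conditions: CH2=C(CH3)MgBr, THF, −78 → 0 °C; sat. aq. NH4Cl
Reagents that add atoms: isopropenylmagnesium bromide, C=C(C)[Mg]Br
Why: Grignard 1,2-addition to the cis-fused bicyclic ketone occurs from the convex β face because the 1,2-acetonide blocks the α face, which sets C8 with its hydroxyl cis to O7 (ribo pattern).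

Step 3
Reactants: 3 isopropenyl allofuranose
Product: 4 3-C-isopropenyl-1,2-O-isopropylidene-α-D-ribo-pentodialdo-1,4-furanose
Conditions: H5IO6, EtOAc, rt
Reagents that add atoms: none
Why: periodic acid hydrolyses the more labile exocyclic 5,6-acetonide and cleaves the glycol in the same flask (Malaprade cleavage), leaving C9 untouched.

Step 4
Reactants: 4 aldehyde
Product: 5 methyl (E)-2-methylenoate on the 1,2-acetonide furanose (C10=C11 E)
Conditions: Ph3P=C(CH3)CO2Me, CH2Cl2, rt
Reagents that add atoms: methyl 2-(triphenylphosphoranylidene)propanoate, COC(=O)C(C)=P(c1ccccc1)(c1ccccc1)c1ccccc1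
Why: Wittig olefination with an α-methyl stabilised ylide gives the E trisubstituted enoate, the geometry the key step needs.

Step 5
Reactants: 5 1,2-acetonide enoate
Product: 6 2,3-O-isopropylidene lactol (O7/O8 acetonide, free anomeric OH, O9 in the furanose ring)
Conditions: acetone, H2SO4 (cat.), rt
Reagents that add atoms: none
Why: acid-catalysed acetal migration under thermodynamic control favours, as for ribose itself, the cis-2,3-diol acetonide with a free anomeric hydroxyl, which masks O7 and the tertiary O8 together and keeps O9 distinguishable.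

Step 6
Reactants: 6 lactol
Product: 7 open-chain (Z)-α-iodoenoate with free 9-OH (iodine on C5 cis to C7, ester C16 trans to C7)
Conditions: Ph3P=CHCO2Me, NIS, CH2Cl2, −20 °C; then 6, 40 °C
Reagents that add atoms: methyl (triphenylphosphoranylidene)acetate, COC(=O)C=P(c1ccccc1)(c1ccccc1)c1ccccc1; N-iodosuccinimide, O=C1CCC(=O)N1I
Why: Wittig olefination of the hydroxy-aldehyde form with the α-iodo stabilised ylide places the ester trans to C7, so iodine marks the site and geometry at which C4 will be attached.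

Step 7
Reactants: 7 hydroxy iodoenoate
Product: 8 9-O-TBS ether of 7
Conditions: TBSOTf, 2,6-lutidine, CH2Cl2, 0 °C
Reagents that add atoms: tert-butyldimethylsilyl triflate, CC(C)(C)[Si](C)(C)OS(=O)(=O)C(F)(F)F
Why: silylation of the only free hydroxyl removes the nucleophile that could add to the iodoenoate.

Step 8
Reactants: 8 diester
Product: 9 iodo diol (C16H2OH on the (Z)-iodoalkene, CH2*OH on the (E)-alkene)
Conditions: DIBAL-H (excess), CH2Cl2, −78 °C; Rochelle salt
Reagents that add atoms: none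
Why: DIBAL-H 1,2-reduction takes both enoates to allylic alcohols in one operation without touching the vinyl iodide or either alkene geometry.

Step 9
Reactants: 10 (S)-4-benzyl-3-propionyl-1,3-oxazolidin-2-one; 11 acrolein
Product: 12 syn-aldol imide, (2S,3R)-3-hydroxy-2-methylpent-4-enoyl
Conditions: n-Bu2BOTf, Et3N, CH2Cl2, 0 °C; 11, −78 → 0 °C; H2O2, MeOH, pH 7 buffer
Reagents that add atoms: none
Why: in the Evans syn-aldol reaction the (Z)-boron enolate reacts through a closed chair on the face opposite the benzyl group, which sets C2.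

Step 10
Reactants: 12 aldol imide
Product: 13 methyl (2S,3R)-3-hydroxy-2-methylpent-4-enoate
Conditions: NaOMe (cat.), MeOH, 0 °C
Reagents that add atoms: methanol, CO
Why: methanolysis at the exocyclic imide carbonyl releases the auxiliary and gives an ester that tolerates the later Ni/Cr coupling.

Step 11
Reactants: 13 hydroxy ester
Product: 14 TBS ether of 13
Conditions: TBSOTf, 2,6-lutidine, CH2Cl2, 0 °C
Reagents that add atoms: tert-butyldimethylsilyl triflate, CC(C)(C)[Si](C)(C)OS(=O)(=O)C(F)(F)F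
Why: standard silylation installs the bulky, non-chelating O2 group on which the facial bias of the key step relies.

Step 12
Reactants: 14 allylic silyl ether
Product: 15 methyl (2S,3R)-3-(TBSO)-2-methyl-5-oxopentanoate (C4 aldehyde)
Conditions: PdCl2(PhCN)2, CuCl2·2H2O, AgNO2 (all cat.), O2 (1 atm), t-BuOH–MeNO2, rt
Reagents that add atoms: dioxygen, O=O
Why: the nitrite-modified, aldehyde-selective Wacker oxidation oxidises the terminal carbon because the allylic silyloxy group inductively disfavours attack at the internal carbon.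

Step 13
Reactants: 9 iodo diol; 15 aldehyde
Product: 16 coupled triol ester (new C4–C5 bond, 4-OH 1,3-anti to O2, C5=C6 geometry retained)
Conditions: CrCl2, NiCl2 (cat.), chiral oxazoline–sulfonamide ligand, Et3N, THF, rt
Reagents that add atoms: none
Why: in the Nozaki–Hiyama–Kishi coupling the C–I bond is activated with retention of geometry, and C4 is set by the chiral ligand on chromium in the sense also favoured by 1,3-anti (polar) induction from the C2 silyloxy group.

Step 14
Reactants: 16 triol ester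
Product: 17 4,16-O-(4-methoxybenzylidene) acetal with free CH2*OH
Conditions: 4-MeOC6H4CH(OMe)2, PPTS (cat.), CH2Cl2, 0 °C → rt
Reagents that add atoms: 4-methoxybenzaldehyde dimethyl acetal, COc1ccc(cc1)C(OC)OC
Why: reversible transacetalisation ends on the only 1,3-diol (O4/O16) as a six-membered acetal with the aryl group equatorial, leaving the remote primary alcohol free.

Step 15
Reactants: 17 hydroxy methyl ester
Product: 18 seco acid
Conditions: Me3SnOH, 1,2-dichloroethane, 70 °C; dilute HCl wash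
Reagents that add atoms: trimethyltin hydroxide, C[Sn](C)(C)O
Why: the mild tin hydroxide ester cleavage avoids β-elimination of the C2 silyloxy group.

Step 16
Reactants: 18 seco acid
Product: 20 14-membered macrolactone (ring C14–O–CH2*–C11=C10–C9–C8–C7–C6=C5–C4–C3–C2–C1), via mixed anhydride 19 (not isolated)
Conditions: 2,4,6-Cl3C6H2COCl, Et3N, THF, rt; then DMAP, toluene (high dilution), 60 °C
Reagents that add atoms: 2,4,6-trichlorobenzoyl chloride (atoms appear in 19 only), O=C(Cl)c1c(Cl)cc(Cl)cc1Cl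
Why: Yamaguchi macrolactonisation of a primary allylic alcohol to an unstrained 14-membered ring is a favourable closure, and any epimerisation at C1 is harmless.

Step 17
Reactants: 20 macrolactone
Product: 22 ten-membered carbocyclic TBS ester (C1 bears Me-15 and C14O2TBS; C10 bears H and isopropenyl; Me-15 anti to H-10), via silyl ketene acetal 21 (not isolated)
Conditions: LDA, THF–HMPA (4:1), −78 °C; TBSCl, −78 °C → rt; then toluene, 90 °C
Reagents that add atoms: tert-butyldimethylsilyl chloride, CC(C)(C)[Si](C)(C)Cl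
Why: Deprotonation of the only enolisable carbonyl (C14) through the open transition state favoured by HMPA puts the bulky C2 branch syn to O-metal, so silylation gives the (Z)-ketene acetal 21, whose unit C1=C14–O–CH2*–C11=C10 is a 1,5-diene inside the large ring and undergoes a suprafacial [3,3] shift that makes C1–C10 and breaks O–CH2*. The closest known reaction type is the Ireland–Claisen four-atom ring contraction of macrolactone silyl ketene acetals, which is precedented for 14 → 10 contractions. The ten-membered carbocycle is closed transannularly rather than end to end: the six-centre chair occupies the place later taken by ring A and is trans-fused to the nascent ring, with both tether bonds (C1–C2 and C10–C9) equatorial. The C1/C10 relationship (Me-15 axial and anti to H-10) follows from the E C10=C11 bond combined with the Z ketene acetal in that chair. The absolute sense comes from the flanking centres: at C10, A(1,3) strain with Me-20 holds H-9 in the alkene plane and C1 bonds anti to the C9–O bond; at C1, A(1,3) strain with the ketene-acetal OTBS holds H-2 inside and C10 bonds anti to the donor C2–C3 bond; both preferences select the same pair of faces. The selectivities needed are ketene acetal geometry, secured by HMPA and by the preference of the large ring for a transoid C2–C1=C14–O unit, and chair over boat, secured by the strain-free trans-bicyclo[8.4.0]-like array.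

Step 18
Reactants: 22 silyl ester
Product: 23 neopentyl primary alcohol (C14H2OH on C1)
Conditions: LiAlH4, Et2O, 0 °C → rt
Reagents that add atoms: none
Why: hydride reduction of the silyl ester is compatible with the silyl ethers, acetals and unactivated alkenes present.

Step 19
Reactants: 23 primary alcohol
Product: 25 (14S)-homoallylic alcohol, via aldehyde 24 (not isolated)
Conditions: [Ir(cod)Cl]2, (S)-SEGPHOS, 4-Cl-3-NO2-C6H3CO2H, Cs2CO3 (all cat.), allyl acetate, THF, 100 °C
Reagents that add atoms: allyl acetate, C=CCOC(C)=O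
Why: iridium-catalysed transfer-hydrogenative carbonyl allylation, precedented for neopentyl alcohols, dehydrogenates 23 to the non-enolisable aldehyde 24 and allylates it under catalyst control, with the ligand antipode chosen to give 14S.

Step 20
Reactants: 25 triene alcohol
Product: 26 bicyclo[8.4.0] compound with ring A closed (C11=C12)
Conditions: (H2IMes)(PCy3)Cl2Ru=CHPh (cat.), CH2Cl2 (dilute), 40 °C
Reagents that add atoms: none
Why: ring-closing metathesis starts at the monosubstituted allyl alkene and closes on the C10 isopropenyl group because that gives a six-membered ring, whereas the C8 isopropenyl group would give an eight-membered one.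

Step 21
Reactants: 26 bis-TBS ether
Product: 27 2,9,14-triol
Conditions: TBAF, THF, 50 °C
Reagents that add atoms: none
Why: fluoride desilylation is safe here because no base-sensitive group is present, and any earlier O2 → O14 silyl migration is inconsequential at this point.

Step 22
Reactants: 27 triol
Product: 28 2,9,14-triacetate
Conditions: Ac2O, DMAP, pyridine, 40 °C
Reagents that add atoms: acetic anhydride, CC(=O)OC(C)=O
Why: DMAP-catalysed acetylation covers all three free secondary hydroxyls while O4, O16, O7 and O8 remain masked as acetals.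

Step 23
Reactants: 28 triacetate
Product: 30 C19 primary alcohol (17S), via B-alkyl-9-BBN adduct 29 (not isolated)
Conditions: 9-BBN, THF, rt → 40 °C; then H2O2, aq. NaOAc, 0 °C
Reagents that add atoms: 9-borabicyclo[3.3.1]nonane (atoms appear in 29 only), B1C2CCCC1CCC2; hydrogen peroxide, OO
Why: hydroboration–oxidation with 9-BBN selects the only 1,1-disubstituted alkene over the two trisubstituted ones, and hydrogen should reach C17 anti to C9 in the rotamer with the small C8–O8 bond next to =CH2, which gives 17S.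

Step 24
Reactants: 30 primary alcohol
Product: 31 C19 carboxylic acid
Conditions: TEMPO (cat.), PhI(OAc)2, MeCN–pH 7 buffer, rt
Reagents that add atoms: water, O
Why: oxoammonium oxidation takes the only free (primary) alcohol to the acid while the other primary position, C16, is still masked.

Step 25
Reactants: 31 acid
Product: 33 γ-lactone 4,16-diol with free 8-OH, via tetrahydroxy acid 32 (not isolated)
Conditions: TFA–H2O–CH2Cl2, 0 °C
Reagents that add atoms: none
Why: acid hydrolysis removes both acetals, and the liberated 7-OH closes the five-membered lactone on C19 spontaneously because O9 is blocked as its acetate.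

Step 26
Reactants: 33 diol
Product: 34 16-acetate
Conditions: AcCl, 2,4,6-collidine, CH2Cl2, −78 °C
Reagents that add atoms: acetyl chloride, CC(=O)Cl
Why: low-temperature acetylation with a hindered base is selective for the primary allylic hydroxyl over the secondary 4-OH and the tertiary 8-OH.

Step 27
Reactants: 34 4-alcohol
Product: 35 target CNP0290502.1
Conditions: (n-PrCO)2O, DMAP, Et3N, CH2Cl2, 0 °C → rt
Reagents that add atoms: butyric anhydride, CCCC(=O)OC(=O)CCC
Why: DMAP-catalysed acylation reaches the only remaining secondary hydroxyl (O4), and the tertiary 8-OH is inert under these conditions.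

**Compound list**
1 | 1,2:5,6-di-O-isopropylidene-α-D-glucofuranose | CC3(C)OC[C@@H](O3)[C@@H](O1)[C@H](O)[C@H]2OC(C)(C)O[C@@H]12 | starting material
2 | 1,2:5,6-di-O-isopropylidene-α-D-ribo-hexofuranos-3-ulose | CC3(C)OC[C@@H](O3)[C@@H](O1)C(=O)[C@H]2OC(C)(C)O[C@@H]12 | intermediate
3 | 3-C-isopropenyl-1,2:5,6-di-O-isopropylidene-α-D-allofuranose | CC3(C)OC[C@@H](O3)[C@@H](O1)[C@@](C(C)=C)(O)[C@H]2OC(C)(C)O[C@@H]12 | intermediate
4 | 3-C-isopropenyl-1,2-O-isopropylidene-α-D-ribo-pentodialdo-1,4-furanose | O=C[C@@H](O1)[C@@](C(C)=C)(O)[C@H]2OC(C)(C)O[C@@H]12 | intermediate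
5 | methyl (E)-2-methylenoate, 1,2-acetonide furanose | COC(=O)/C(C)=C/[C@@H](O1)[C@@](C(C)=C)(O)[C@H]2OC(C)(C)O[C@@H]12 | intermediate
6 | 2,3-O-isopropylidene lactol (O7/O8 acetonide) | COC(=O)/C(C)=C/[C@@H](O1)[C@@]2(C(C)=C)OC(C)(C)O[C@H]2C1O | intermediate
7 | open-chain (Z)-α-iodoenoate, free 9-OH | COC(=O)/C(C)=C/[C@@H](O)[C@@]1(C(C)=C)OC(C)(C)O[C@H]1/C=C(\I)C(=O)OC | intermediate
8 | 9-O-TBS ether of 7 | COC(=O)/C(C)=C/[C@@H](O[Si](C)(C)C(C)(C)C)[C@@]1(C(C)=C)OC(C)(C)O[C@H]1/C=C(\I)C(=O)OC | intermediate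
9 | iodo diol (C5–C11 fragment) | OC/C(C)=C/[C@@H](O[Si](C)(C)C(C)(C)C)[C@@]1(C(C)=C)OC(C)(C)O[C@H]1/C=C(\I)CO | intermediate
10 | (S)-4-benzyl-3-propionyl-1,3-oxazolidin-2-one | CCC(=O)N1[C@@H](Cc2ccccc2)COC1=O | starting material
11 | acrolein | C=CC=O | starting material
12 | syn-aldol imide | C=C[C@@H](O)[C@H](C)C(=O)N1[C@@H](Cc2ccccc2)COC1=O | intermediate
13 | methyl (2S,3R)-3-hydroxy-2-methylpent-4-enoate | C=C[C@@H](O)[C@H](C)C(=O)OC | intermediate
14 | TBS ether of 13 | C=C[C@@H](O[Si](C)(C)C(C)(C)C)[C@H](C)C(=O)OC | intermediate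
15 | methyl (2S,3R)-3-(TBSO)-2-methyl-5-oxopentanoate | O=CC[C@@H](O[Si](C)(C)C(C)(C)C)[C@H](C)C(=O)OC | intermediate
16 | coupled triol ester | OC/C(C)=C/[C@@H](O[Si](C)(C)C(C)(C)C)[C@@]1(C(C)=C)OC(C)(C)O[C@H]1/C=C(\[C@H](O)C[C@@H](O[Si](C)(C)C(C)(C)C)[C@H](C)C(=O)OC)CO | intermediate
17 | 4,16-O-(4-methoxybenzylidene) hydroxy ester | OC/C(C)=C/[C@@H](O[Si](C)(C)C(C)(C)C)[C@@]1(C(C)=C)OC(C)(C)O[C@H]1/C=C2\[C@@H](C[C@@H](O[Si](C)(C)C(C)(C)C)[C@H](C)C(=O)OC)O[C@H](c3ccc(OC)cc3)OC2 | intermediate
18 | seco acid | OC/C(C)=C/[C@@H](O[Si](C)(C)C(C)(C)C)[C@@]1(C(C)=C)OC(C)(C)O[C@H]1/C=C2\[C@@H](C[C@@H](O[Si](C)(C)C(C)(C)C)[C@H](C)C(=O)O)O[C@H](c3ccc(OC)cc3)OC2 | intermediate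
19 | mixed 2,4,6-trichlorobenzoic anhydride | OC/C(C)=C/[C@@H](O[Si](C)(C)C(C)(C)C)[C@@]1(C(C)=C)OC(C)(C)O[C@H]1/C=C2\[C@@H](C[C@@H](O[Si](C)(C)C(C)(C)C)[C@H](C)C(=O)OC(=O)c3c(Cl)cc(Cl)cc3Cl)O[C@H](c3ccc(OC)cc3)OC2 | intermediate
20 | 14-membered macrolactone | O=C1OC/C(C)=C/[C@@H](O[Si](C)(C)C(C)(C)C)[C@@]2(C(C)=C)OC(C)(C)O[C@H]2/C=C3\[C@@H](C[C@@H](O[Si](C)(C)C(C)(C)C)[C@@H]1C)O[C@H](c4ccc(OC)cc4)OC3 | intermediate
21 | (Z)-silyl ketene acetal | C/C1=C(/O[Si](C)(C)C(C)(C)C)OC/C(C)=C/[C@@H](O[Si](C)(C)C(C)(C)C)[C@@]2(C(C)=C)OC(C)(C)O[C@H]2/C=C3\[C@@H](C[C@H]1O[Si](C)(C)C(C)(C)C)O[C@H](c4ccc(OC)cc4)OC3 | intermediate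
22 | ten-membered carbocyclic TBS ester | C=C(C)[C@@H]1[C@@H](O[Si](C)(C)C(C)(C)C)[C@@]2(C(C)=C)OC(C)(C)O[C@H]2/C=C3\[C@@H](C[C@@H](O[Si](C)(C)C(C)(C)C)[C@@]1(C)C(=O)O[Si](C)(C)C(C)(C)C)O[C@H](c4ccc(OC)cc4)OC3 | intermediate
23 | neopentyl alcohol | C=C(C)[C@@H]1[C@@H](O[Si](C)(C)C(C)(C)C)[C@@]2(C(C)=C)OC(C)(C)O[C@H]2/C=C3\[C@@H](C[C@@H](O[Si](C)(C)C(C)(C)C)[C@@]1(C)CO)O[C@H](c4ccc(OC)cc4)OC3 | intermediate
24 | C14 aldehyde | C=C(C)[C@@H]1[C@@H](O[Si](C)(C)C(C)(C)C)[C@@]2(C(C)=C)OC(C)(C)O[C@H]2/C=C3\[C@@H](C[C@@H](O[Si](C)(C)C(C)(C)C)[C@@]1(C)C=O)O[C@H](c4ccc(OC)cc4)OC3 | intermediate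
25 | (14S)-homoallylic alcohol | C=C(C)[C@@H]1[C@@H](O[Si](C)(C)C(C)(C)C)[C@@]2(C(C)=C)OC(C)(C)O[C@H]2/C=C3\[C@@H](C[C@@H](O[Si](C)(C)C(C)(C)C)[C@@]1(C)[C@@H](O)CC=C)O[C@H](c4ccc(OC)cc4)OC3 | intermediate
26 | bicyclic metathesis product | COc1ccc(cc1)[C@H]1O[C@@H]2C[C@@H](O[Si](C)(C)C(C)(C)C)[C@@]3(C)[C@@H](O)CC=C(C)[C@@H]3[C@@H](O[Si](C)(C)C(C)(C)C)[C@@]4(C(C)=C)OC(C)(C)O[C@H]4/C=C\2CO1 | intermediate
27 | 2,9,14-triol | COc1ccc(cc1)[C@H]1O[C@@H]2C[C@@H](O)[C@@]3(C)[C@@H](O)CC=C(C)[C@@H]3[C@@H](O)[C@@]4(C(C)=C)OC(C)(C)O[C@H]4/C=C\2CO1 | intermediate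
28 | 2,9,14-triacetate | COc1ccc(cc1)[C@H]1O[C@@H]2C[C@@H](OC(C)=O)[C@@]3(C)[C@@H](OC(C)=O)CC=C(C)[C@@H]3[C@@H](OC(C)=O)[C@@]4(C(C)=C)OC(C)(C)O[C@H]4/C=C\2CO1 | intermediate
29 | B-alkyl-9-BBN adduct | COc1ccc(cc1)[C@H]1O[C@@H]2C[C@@H](OC(C)=O)[C@@]3(C)[C@@H](OC(C)=O)CC=C(C)[C@@H]3[C@@H](OC(C)=O)[C@@]4([C@@H](C)CB5C6CCCC5CCC6)OC(C)(C)O[C@H]4/C=C\2CO1 | intermediate
30 | C19 primary alcohol | COc1ccc(cc1)[C@H]1O[C@@H]2C[C@@H](OC(C)=O)[C@@]3(C)[C@@H](OC(C)=O)CC=C(C)[C@@H]3[C@@H](OC(C)=O)[C@@]4([C@@H](C)CO)OC(C)(C)O[C@H]4/C=C\2CO1 | intermediate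
31 | C19 carboxylic acid | COc1ccc(cc1)[C@H]1O[C@@H]2C[C@@H](OC(C)=O)[C@@]3(C)[C@@H](OC(C)=O)CC=C(C)[C@@H]3[C@@H](OC(C)=O)[C@@]4([C@@H](C)C(=O)O)OC(C)(C)O[C@H]4/C=C\2CO1 | intermediate
32 | tetrahydroxy acid | O[C@@H]1C[C@@H](OC(C)=O)[C@@]2(C)[C@@H](OC(C)=O)CC=C(C)[C@@H]2[C@@H](OC(C)=O)[C@@]([C@@H](C)C(=O)O)(O)[C@H](/C=C\1CO)O | intermediate
33 | γ-lactone 4,16-diol | O[C@@H]1C[C@@H](OC(C)=O)[C@@]2(C)[C@@H](OC(C)=O)CC=C(C)[C@@H]2[C@@H](OC(C)=O)[C@@]2(O)[C@H](/C=C\1CO)OC(=O)[C@@H]2C | intermediate
34 | 16-acetate, free 4-OH | O[C@@H]1C[C@@H](OC(C)=O)[C@@]2(C)[C@@H](OC(C)=O)CC=C(C)[C@@H]2[C@@H](OC(C)=O)[C@@]2(O)[C@H](/C=C\1COC(C)=O)OC(=O)[C@@H]2C | intermediate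
35 | CNP0290502.1 | CCCC(=O)O[C@@H]1C[C@@H](OC(C)=O)[C@@]2(C)[C@@H](OC(C)=O)CC=C(C)[C@@H]2[C@@H](OC(C)=O)[C@@]2(O)[C@H](/C=C\1COC(C)=O)OC(=O)[C@@H]2C | target

Total step count: 27. Longest linear sequence: 23 steps (steps 1–8, then 13–27).

**Steps most likely to fail**

Step 17. The enolate may lose the C2 silyloxy group by β-elimination, enolisation may give the wrong ketene acetal geometry, or part of the material may react through a boat array; each of these erodes the C1/C10 relationship. The fallback replaces the enolate Claisen by a neutral aliphatic Claisen and sets out from 20. DIBAL-H at −78 °C with in situ acetylation (Ac2O, DMAP, pyridine) gives the α-acetoxy ether F1. TMSOTf/i-Pr2NEt then removes acetic acid to give the macrocyclic allyl vinyl ether F2, in which C2 is trans to the ring oxygen, the less strained in-ring geometry. Heating in toluene or xylene contracts the ring through the same chair directly to aldehyde 24. There the fallback comes back to the route: 24 is allylated under the conditions of step 19 with i-PrOH as hydrogen donor.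

Step 23. The hindered isopropenyl group may react slowly, and facial selectivity at C17 may be poor. The fallback replaces kinetic by thermodynamic control of C17 and sets out from 30 taken on as a C17 epimer mixture. Steps 24 and 25 are run as written. The 17-epimeric lactone diol F3 formed beside 33 is equilibrated with catalytic DBU in toluene through the lactone enolate. This should favour Me-18 cis to the small 8-OH and trans to C9. The fallback comes back to the route at 33.

Step 6. The bulky α-iodo ylide may olefinate sluggishly, and the liberated 9-OH may close onto the iodoenoate by oxa-Michael addition. The fallback builds the iodoalkene from an alkyne and sets out from 6.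
- Seyferth–Gilbert homologation with the Ohira–Bestmann reagent (K2CO3, MeOH) gives the terminal alkyne F4.
- TBSOTf/2,6-lutidine gives the silyl ether F5.
- DIBAL-H gives the allylic alcohol F6.
- n-BuLi (2 equiv) and paraformaldehyde give the propargylic diol F7.
- Hydroxyl-directed ruthenium-catalysed trans-hydrostannation ([Cp*RuCl]4, Bu3SnH) gives the (Z)-alkenylstannane F8 with tin on C5.
- Iododestannylation with I2 comes back to the route at 9.

**Further compounds**
F1 | step 17 | α-acetoxy ether (C14 acetal, mixture at C14) | CC(=O)OC1OC/C(C)=C/[C@@H](O[Si](C)(C)C(C)(C)C)[C@@]2(C(C)=C)OC(C)(C)O[C@H]2/C=C3\[C@@H](C[C@@H](O[Si](C)(C)C(C)(C)C)[C@@H]1C)O[C@H](c4ccc(OC)cc4)OC3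
F2 | step 17 | macrocyclic allyl vinyl ether | C/C1=C\OC/C(C)=C/[C@@H](O[Si](C)(C)C(C)(C)C)[C@@]2(C(C)=C)OC(C)(C)O[C@H]2/C=C3\[C@@H](C[C@H]1O[Si](C)(C)C(C)(C)C)O[C@H](c4ccc(OC)cc4)OC3
F3 | step 23 | 17-epimeric lactone diol | O[C@@H]1C[C@@H](OC(C)=O)[C@@]2(C)[C@@H](OC(C)=O)CC=C(C)[C@@H]2[C@@H](OC(C)=O)[C@@]2(O)[C@H](/C=C\1CO)OC(=O)[C@H]2C
F4 | step 6 | terminal alkyne, free 9-OH | COC(=O)/C(C)=C/[C@@H](O)[C@@]1(C(C)=C)OC(C)(C)O[C@H]1C#C
F5 | step 6 | silyl ether of the alkyne | COC(=O)/C(C)=C/[C@@H](O[Si](C)(C)C(C)(C)C)[C@@]1(C(C)=C)OC(C)(C)O[C@H]1C#C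
F6 | step 6 | allylic alcohol alkyne | OC/C(C)=C/[C@@H](O[Si](C)(C)C(C)(C)C)[C@@]1(C(C)=C)OC(C)(C)O[C@H]1C#C
F7 | step 6 | propargylic diol | OC/C(C)=C/[C@@H](O[Si](C)(C)C(C)(C)C)[C@@]1(C(C)=C)OC(C)(C)O[C@H]1C#CCO
F8 | step 6 | (Z)-alkenylstannane | OC/C(C)=C/[C@@H](O[Si](C)(C)C(C)(C)C)[C@@]1(C(C)=C)OC(C)(C)O[C@H]1/C=C(\[Sn](CCCC)(CCCC)CCCC)CO
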